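**Retrosynthetic overview** (target numbering: C3 = i‑Pr carbinol, C3a = ring‑fusion CH, C4 = ester carbinol, C6 = tertiary allylic carbinol, C7=C8, C8a = methyl‑bearing quaternary carbon)
1. Target 33 ⇐ acylation of triol 30; its C6 carbinol and C7=C8 alkene ⇐ C6=C7 cycloheptene 26 by hydroxyl‑directed epoxidation, selenolate opening and selenoxide elimination.
2. Seven‑membered ring (formed last) ⇐ RCM of an allyl group on C8a and a methallyl chain; the C4–C5 bond ⇐ chelation‑controlled methallylation of β‑hydroxy aldehyde 23 with methallyl bromide 24 (key fragment union).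
3. Aldehyde 23 ⇐ cis‑fused bicyclic γ‑lactone 16: lactone carbonyl → allyl (DIBAL, two Wittig reactions); CH2OSi appendage → CHO (periodate).
4. Five‑membered ring (formed second, on the lactone template) ⇐ Michael addition of dithiane 9 to butenolide 6, intramolecular enolate alkylation, angular methylation, ketone unmasking, convex‑face i‑Pr addition.
5. Butenolide 6 (first, temporary ring) ⇐ D‑mannitol diacetonide 1; every stereocentre descends from its carbinol carbon.

Assumption: the SMILES is taken literally (cis ring fusion; 3R,3aS,4S,6R,8aS); anions, organometallic forms, onium salts and other short‑lived activated species (ylide adducts, periodate esters, O‑acylisourea) count as part of the conditions and are not numbered.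

**Step 1**
Reactants: 1 1,2:5,6-di-O-isopropylidene-D-mannitol
Product: 2 (R)-2,2-dimethyl-1,3-dioxolane-4-carbaldehyde (two equivalents)
Conditions: NaIO4, aq. NaHCO3, CH2Cl2, rt
Reagents that add atoms: none
Why: Malaprade glycol cleavage of the only free 1,2-diol gives two molecules of the aldehyde without touching the acetonides or the stereocentre.

**Step 2**
Reactants: 2 (R)-glyceraldehyde acetonide
Product: 3 methyl (Z)-3-[(S)-2,2-dimethyl-1,3-dioxolan-4-yl]prop-2-enoate
Conditions: Ph3P=CHCO2Me, MeOH, 0 °C (Z:E about 8:1, Z isomer purified)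
Reagents that add atoms: methyl (triphenylphosphoranylidene)acetate, COC(=O)C=P(c1ccccc1)(c1ccccc1)c1ccccc1
Why: Wittig olefination of an α-alkoxy aldehyde with a stabilised ylide is Z-selective in methanol, giving the cis enoate needed for lactonisation.

**Step 3**
Reactants: 3 Z-enoate acetonide
Product: 5 (S)-5-(hydroxymethyl)furan-2(5H)-one, via Z-dihydroxy ester 4 (not isolated)
Conditions: cat. H2SO4, MeOH–H2O, rt
Reagents that add atoms: none
Why: Acid-catalysed acetonide hydrolysis followed by spontaneous lactonisation (intramolecular transesterification) of the cis γ-hydroxy enoate leaves the C–O stereocentre untouched.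

**Step 4**
Reactants: 5 (S)-5-(hydroxymethyl)furan-2(5H)-one
Product: 6 (S)-5-{[tert-butyl(diphenyl)silyl]oxymethyl}furan-2(5H)-one
Conditions: TBDPSCl, imidazole, DMF, 0 °C → rt
Reagents that add atoms: tert-butyl(chloro)diphenylsilane, CC(C)(C)[Si](Cl)(c1ccccc1)c1ccccc1
Why: Silyl ether formation at the primary alcohol installs the bulky group that shields one face of the butenolide.

**Step 5**
Reactants: 7 1,3-dithiane; 8 (2-bromoethoxy)(tert-butyl)dimethylsilane
Product: 9 tert-butyl[2-(1,3-dithian-2-yl)ethoxy]dimethylsilane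
Conditions: n-BuLi, THF, −30 °C; then 8, −78 °C → rt
Reagents that add atoms: none
Why: Corey–Seebach alkylation of the lithiated dithiane with a primary bromide gives the masked acyl anion carrying the two-carbon tether.

**Step 6**
Reactants: 6 silyl butenolide; 9 dithiane
Product: 10 (4S,5S)-4-(2-substituted dithianyl)-5-(silyloxymethyl)oxolan-2-one (trans)
Conditions: 9, n-BuLi, THF, −25 °C; DMPU, then 6, −78 °C; AcOH
Reagents that add atoms: none
Why: Michael addition of the sulfur-stabilised carbanion to the butenolide occurs anti to the silyloxymethyl group, so the future C3a centre is set from the chiral-pool carbon.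

**Step 7**
Reactants: 10 Michael adduct
Product: 11 primary alcohol
Conditions: PPTS, MeOH, rt
Reagents that add atoms: none
Why: Acid-catalysed methanolysis (protecting-group removal) cleaves the primary TBS ether selectively in the presence of the TBDPS ether, the dithiane and the lactone.

**Step 8**
Reactants: 11 primary alcohol
Product: 12 primary iodide
Conditions: I2, PPh3, imidazole, CH2Cl2, 0 °C → rt
Reagents that add atoms: iodine, II
Why: Appel-type iodination turns the primary alcohol into a leaving group without involving any stereocentre.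

**Step 9**
Reactants: 12 primary iodide
Product: 13 cis-fused spiro-dithiane bicyclic lactone
Conditions: LDA, THF, −78 → 0 °C
Reagents that add atoms: none
Why: Intramolecular lactone enolate alkylation (5-exo-tet) closes the cyclopentane, which can only be cis-fused to the γ-lactone.

**Step 10**
Reactants: 13 bicyclic lactone
Product: 14 angular-methyl bicyclic lactone
Conditions: LDA, THF, −78 °C; MeI, DMPU, −78 → −20 °C
Reagents that add atoms: iodomethane, CI
Why: Enolate alkylation at the ring-fusion carbon takes place on the convex face and must keep the cis-bicyclo[3.3.0] fusion, creating the C8a quaternary centre with methyl cis to H-3a.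

**Step 11**
Reactants: 14 methylated dithiane lactone
Product: 15 keto lactone
Conditions: MeI, CaCO3, MeCN–H2O (4:1), 45 °C
Reagents that add atoms: water, O
Why: Alkylative dithiane hydrolysis (S-methylation then hydrolysis) unmasks the ketone under near-neutral conditions that spare the β-acyloxy ketone and the silyl ether.

**Step 12**
Reactants: 15 keto lactone
Product: 16 tertiary alcohol (i-Pr on the convex face)
Conditions: i-PrMgCl, CeCl3, THF, −78 °C
Reagents that add atoms: isopropylmagnesium chloride, CC(C)[Mg]Cl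
Why: Imamoto organocerium 1,2-addition suppresses enolisation and β-elimination, and attack on the convex face of the cis-bicycle places isopropyl cis to H-3a and the hydroxyl on the lactone side (C3 = R).

**Step 13**
Reactants: 16 tertiary alcohol
Product: 17 triethylsilyl ether
Conditions: Et3SiOTf, 2,6-lutidine, CH2Cl2, 0 °C → rt
Reagents that add atoms: triethylsilyl trifluoromethanesulfonate, CC[Si](CC)(CC)OS(=O)(=O)C(F)(F)F
Why: Silyl triflate silylation protects the hindered tertiary alcohol so that only the secondary oxygen can close onto the aldehyde made in step 15.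

**Step 14**
Reactants: 17 silyl-protected lactone
Product: 18 γ-lactol (anomer mixture)
Conditions: i-Bu2AlH, CH2Cl2, −78 °C; aq. KNaC4H4O6
Reagents that add atoms: none
Why: Low-temperature DIBAL reduction of a lactone stops at the lactol because the aluminium hemiacetal is stable until work-up.

**Step 15**
Reactants: 18 γ-lactol
Product: 20 δ-lactol (anomer mixture), via methyl enol ether 19 (not isolated)
Conditions: MeOCH2PPh3Cl, KOt-Bu, THF, 0 °C → rt; then PPTS, THF–H2O, 45 °C
Reagents that add atoms: (methoxymethyl)triphenylphosphonium chloride, COC[P+](c1ccccc1)(c1ccccc1)c1ccccc1.[Cl-]; water, O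
Why: Wittig methoxymethylenation of the open hydroxy aldehyde and enol ether hydrolysis give a one-carbon homologation, the new aldehyde closing onto the secondary hydroxyl as a six-membered lactol.

**Step 16**
Reactants: 20 δ-lactol
Product: 21 allyl compound with free secondary alcohol
Conditions: Ph3PCH3Br, KOt-Bu, THF, 0 → 50 °C
Reagents that add atoms: methyltriphenylphosphonium bromide, C[P+](c1ccccc1)(c1ccccc1)c1ccccc1.[Br-]
Why: Wittig methylenation of the lactol through its open aldehyde form gives the allyl group on C8a and frees the secondary alcohol.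

**Step 17**
Reactants: 21 bis-silyl ether
Product: 22 triol
Conditions: Bu4NF, THF, rt → 50 °C
Reagents that add atoms: none
Why: Fluoride-mediated desilylation removes both silyl ethers and exposes the terminal 1,2-diol and the tertiary hydroxyl.

**Step 18**
Reactants: 22 triol
Product: 23 β-hydroxy aldehyde
Conditions: NaIO4, THF–H2O, pH 7, 0 °C
Reagents that add atoms: none
Why: Malaprade cleavage of the terminal 1,2-diol excises the chiral-pool carbon as formaldehyde and leaves the C4 aldehyde, the 1,3-related tertiary hydroxyl being inert.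

**Step 19** (key step)
Reactants: 23 β-hydroxy aldehyde; 24 3-bromo-2-methylprop-1-ene
Product: 25 homoallylic diol (4S carbinol)
Conditions: 24 (3 equiv), indium powder (2 equiv), THF–H2O (1:1), rt
Reagents that add atoms: none
Why: In this Barbier-type carbonyl allylation the free tertiary hydroxyl and the aldehyde oxygen bind the metal (Cram-chelate control), so the carbonyl is held syn to the C–O bond and the methallyl group enters from the face next to H-3a and not the quaternary carbon, forming the C4–C5 bond with 4S configuration.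

**Step 20**
Reactants: 25 diene diol
Product: 26 cis-fused cycloheptene diol
Conditions: second-generation Grubbs catalyst RuCl2(=CHPh)(H2IMes)(PCy3) (5 mol %), CH2Cl2 (5 mM), 40 °C
Reagents that add atoms: none
Why: Ring-closing metathesis of the allyl and methallyl chains, which are cis on the cyclopentane, closes the seven-membered ring as a trisubstituted cycloalkene with loss of ethene.

**Step 21**
Reactants: 26 cycloheptene diol
Product: 27 epoxy diol
Conditions: VO(acac)2 (5 mol %), t-BuOOH, CH2Cl2, 0 °C → rt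
Reagents that add atoms: tert-butyl hydroperoxide, CC(C)(C)OO
Why: Homoallylic hydroxyl-directed epoxidation (Sharpless–Michaelson type) delivers oxygen to the alkene face on the side of the C4 hydroxyl, setting C6 as R.

**Step 22**
Reactants: 27 epoxy diol
Product: 30 triol with C7=C8 alkene, via phenylselenide 28 (not isolated), via selenoxide 29 (not isolated)
Conditions: PhSeSePh, NaBH4, EtOH, 78 °C; then H2O2, pyridine, THF, 0 °C → rt
Reagents that add atoms: none
Why: In the Sharpless–Lauer sequence the selenolate opens the epoxide by SN2 attack at the secondary carbon, and selenoxide syn-elimination can only go towards C8 because C6 bears no hydrogen, giving the tertiary allylic alcohol with C6 retained.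

**Step 23**
Reactants: 30 triol; 31 4-[(tert-butyldimethylsilyl)oxy]benzoic acid
Product: 32 silyl-protected C4 ester
Conditions: DCC, DMAP, CH2Cl2, rt
Reagents that add atoms: none
Why: Steglich esterification acylates only the secondary hydroxyl, the two tertiary hydroxyls being too hindered to react.

**Step 24**
Reactants: 32 silyl-protected ester
Product: 33 target
Conditions: Bu4NF, AcOH, THF, 0 °C
Reagents that add atoms: none
Why: Buffered fluoride desilylation cleaves the aryl silyl ether without touching the benzoate or the acid-sensitive tertiary allylic alcohol.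

**Compound list**
1 | 1,2:5,6-di-O-isopropylidene-D-mannitol, (1S,2S)-1,2-bis[(4R)-2,2-dimethyl-1,3-dioxolan-4-yl]ethane-1,2-diol | CC1(C)OC[C@@H](O1)[C@@H](O)[C@H](O)[C@H]1COC(C)(C)O1 | starting material
2 | (4R)-2,2-dimethyl-1,3-dioxolane-4-carbaldehyde | CC1(C)OC[C@@H](O1)C=O | intermediate
3 | methyl (2Z)-3-[(4S)-2,2-dimethyl-1,3-dioxolan-4-yl]prop-2-enoate | CC1(C)OC[C@@H](O1)/C=C\C(=O)OC | intermediate
4 | methyl (2Z,4S)-4,5-dihydroxypent-2-enoate | COC(=O)/C=C\[C@H](O)CO | intermediate (not isolated)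
5 | (5S)-5-(hydroxymethyl)furan-2(5H)-one | OC[C@H]1OC(=O)C=C1 | intermediate
6 | (5S)-5-{[tert-butyl(diphenyl)silyl]oxymethyl}furan-2(5H)-one | CC(C)(C)[Si](OC[C@H]1OC(=O)C=C1)(c1ccccc1)c1ccccc1 | intermediate
7 | 1,3-dithiane | C1CSCSC1 | starting material
8 | (2-bromoethoxy)(tert-butyl)dimethylsilane | CC(C)(C)[Si](C)(C)OCCBr | starting material
9 | tert-butyl[2-(1,3-dithian-2-yl)ethoxy]dimethylsilane | CC(C)(C)[Si](C)(C)OCCC1SCCCS1 | intermediate
10 | (4S,5S)-5-{[tert-butyl(diphenyl)silyl]oxymethyl}-4-{2-[2-(tert-butyldimethylsilyloxy)ethyl]-1,3-dithian-2-yl}oxolan-2-one | O=C1C[C@H](C2(CCO[Si](C)(C)C(C)(C)C)SCCCS2)[C@@H](CO[Si](c3ccccc3)(c3ccccc3)C(C)(C)C)O1 | intermediate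
11 | (4S,5S)-5-{[tert-butyl(diphenyl)silyl]oxymethyl}-4-[2-(2-hydroxyethyl)-1,3-dithian-2-yl]oxolan-2-one | O=C1C[C@H](C2(CCO)SCCCS2)[C@@H](CO[Si](c3ccccc3)(c3ccccc3)C(C)(C)C)O1 | intermediate
12 | (4S,5S)-5-{[tert-butyl(diphenyl)silyl]oxymethyl}-4-[2-(2-iodoethyl)-1,3-dithian-2-yl]oxolan-2-one | O=C1C[C@H](C2(CCI)SCCCS2)[C@@H](CO[Si](c3ccccc3)(c3ccccc3)C(C)(C)C)O1 | intermediate
13 | (3S,3aS,6aR)-3-{[tert-butyl(diphenyl)silyl]oxymethyl}tetrahydrospiro[cyclopenta[c]furan-4,2'-[1,3]dithian]-1(3H)-one, cis-fused | O=C1O[C@H](CO[Si](c2ccccc2)(c2ccccc2)C(C)(C)C)[C@@H]2[C@H]1CCC21SCCCS1 | intermediate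
14 | (3S,3aS,6aR)-3-{[tert-butyl(diphenyl)silyl]oxymethyl}-6a-methyltetrahydrospiro[cyclopenta[c]furan-4,2'-[1,3]dithian]-1(3H)-one | C[C@@]12CCC3(SCCCS3)[C@@H]1[C@@H](CO[Si](c4ccccc4)(c4ccccc4)C(C)(C)C)OC2=O | intermediate
15 | (3S,3aS,6aR)-3-{[tert-butyl(diphenyl)silyl]oxymethyl}-6a-methyltetrahydro-1H-cyclopenta[c]furan-1,4(3H)-dione | C[C@@]12CCC(=O)[C@@H]1[C@@H](CO[Si](c3ccccc3)(c3ccccc3)C(C)(C)C)OC2=O | intermediate
16 | (3S,3aS,4R,6aR)-3-{[tert-butyl(diphenyl)silyl]oxymethyl}-4-hydroxy-6a-methyl-4-(propan-2-yl)hexahydro-1H-cyclopenta[c]furan-1-one | C[C@@]12CC[C@@](O)(C(C)C)[C@@H]1[C@@H](CO[Si](c3ccccc3)(c3ccccc3)C(C)(C)C)OC2=O | intermediate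
17 | (3S,3aS,4R,6aR)-3-{[tert-butyl(diphenyl)silyl]oxymethyl}-6a-methyl-4-(propan-2-yl)-4-[(triethylsilyl)oxy]hexahydro-1H-cyclopenta[c]furan-1-one | C[C@@]12CC[C@@](O[Si](CC)(CC)CC)(C(C)C)[C@@H]1[C@@H](CO[Si](c3ccccc3)(c3ccccc3)C(C)(C)C)OC2=O | intermediate
18 | (3S,3aS,4R,6aR)-3-{[tert-butyl(diphenyl)silyl]oxymethyl}-6a-methyl-4-(propan-2-yl)-4-[(triethylsilyl)oxy]hexahydro-1H-cyclopenta[c]furan-1-ol (anomer mixture) | C[C@@]12CC[C@@](O[Si](CC)(CC)CC)(C(C)C)[C@@H]1[C@@H](CO[Si](c3ccccc3)(c3ccccc3)C(C)(C)C)OC2O | intermediate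
19 | (1S)-2-{[tert-butyl(diphenyl)silyl]oxy}-1-[(1S,2R,5S)-5-(2-methoxyethenyl)-5-methyl-2-(propan-2-yl)-2-(triethylsilyloxy)cyclopentyl]ethan-1-ol (E/Z mixture) | COC=C[C@]1(C)CC[C@@](O[Si](CC)(CC)CC)(C(C)C)[C@@H]1[C@H](O)CO[Si](c2ccccc2)(c2ccccc2)C(C)(C)C | intermediate (not isolated)
20 | (1S,4aS,7R,7aS)-1-{[tert-butyl(diphenyl)silyl]oxymethyl}-4a-methyl-7-(propan-2-yl)-7-[(triethylsilyl)oxy]octahydrocyclopenta[c]pyran-3-ol (anomer mixture) | OC1C[C@]2(C)CC[C@@](O[Si](CC)(CC)CC)(C(C)C)[C@@H]2[C@@H](CO[Si](c3ccccc3)(c3ccccc3)C(C)(C)C)O1 | intermediate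
21 | (1S)-2-{[tert-butyl(diphenyl)silyl]oxy}-1-[(1S,2R,5S)-5-methyl-2-(propan-2-yl)-5-(prop-2-en-1-yl)-2-(triethylsilyloxy)cyclopentyl]ethan-1-ol | C=CC[C@]1(C)CC[C@@](O[Si](CC)(CC)CC)(C(C)C)[C@@H]1[C@H](O)CO[Si](c2ccccc2)(c2ccccc2)C(C)(C)C | intermediate
22 | (1S)-1-[(1S,2R,5S)-2-hydroxy-5-methyl-2-(propan-2-yl)-5-(prop-2-en-1-yl)cyclopentyl]ethane-1,2-diol | C=CC[C@]1(C)CC[C@@](O)(C(C)C)[C@@H]1[C@H](O)CO | intermediate
23 | (1R,2R,5S)-2-hydroxy-5-methyl-2-(propan-2-yl)-5-(prop-2-en-1-yl)cyclopentane-1-carbaldehyde | C=CC[C@]1(C)CC[C@@](O)(C(C)C)[C@@H]1C=O | intermediate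
24 | 3-bromo-2-methylprop-1-ene (methallyl bromide) | CC(=C)CBr | starting material
25 | (1S)-1-[(1S,2R,5S)-2-hydroxy-5-methyl-2-(propan-2-yl)-5-(prop-2-en-1-yl)cyclopentyl]-3-methylbut-3-en-1-ol | C=CC[C@]1(C)CC[C@@](O)(C(C)C)[C@@H]1[C@@H](O)CC(C)=C | intermediate
26 | (3R,3aS,4S,8aS)-6,8a-dimethyl-3-(propan-2-yl)-1,2,3,3a,4,5,8,8a-octahydroazulene-3,4-diol | CC(C)[C@]1(O)CC[C@@]2(C)CC=C(C)C[C@H](O)[C@@H]12 | intermediate
27 | (3R,3aS,4S,6R,7S,8aS)-6,7-epoxy-6,8a-dimethyl-3-(propan-2-yl)decahydroazulene-3,4-diol (epoxide cis to the 4-OH) | CC(C)[C@]1(O)CC[C@@]2(C)C[C@@H]3O[C@]3(C)C[C@H](O)[C@@H]12 | intermediate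
28 | (3R,3aS,4S,6R,7R,8aS)-6,8a-dimethyl-7-(phenylselanyl)-3-(propan-2-yl)decahydroazulene-3,4,6-triol | CC(C)[C@]1(O)CC[C@@]2(C)C[C@@H]([Se]c3ccccc3)[C@](C)(O)C[C@H](O)[C@@H]12 | intermediate (not isolated)
29 | (3R,3aS,4S,6R,7R,8aS)-6,8a-dimethyl-7-(phenylseleninyl)-3-(propan-2-yl)decahydroazulene-3,4,6-triol (mixture at selenium) | CC(C)[C@]1(O)CC[C@@]2(C)C[C@@H]([Se](=O)c3ccccc3)[C@](C)(O)C[C@H](O)[C@@H]12 | intermediate (not isolated)
30 | (3R,3aS,4S,6R,8aS)-6,8a-dimethyl-3-(propan-2-yl)-1,2,3,3a,4,5,6,8a-octahydroazulene-3,4,6-triol | CC(C)[C@]1(O)CC[C@@]2(C)C=C[C@](C)(O)C[C@H](O)[C@@H]12 | intermediate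
31 | 4-[(tert-butyldimethylsilyl)oxy]benzoic acid | CC(C)(C)[Si](C)(C)Oc1ccc(cc1)C(=O)O | starting material
32 | (3R,3aS,4S,6R,8aS)-3,6-dihydroxy-6,8a-dimethyl-3-(propan-2-yl)-1,2,3,3a,4,5,6,8a-octahydroazulen-4-yl 4-[(tert-butyldimethylsilyl)oxy]benzoate | CC(C)[C@]1(O)CC[C@@]2(C)C=C[C@](C)(O)C[C@H](OC(=O)c3ccc(O[Si](C)(C)C(C)(C)C)cc3)[C@@H]12 | intermediate
33 | (3R,3aS,4S,6R,8aS)-3,6-dihydroxy-6,8a-dimethyl-3-(propan-2-yl)-1,2,3,3a,4,5,6,8a-octahydroazulen-4-yl 4-hydroxybenzoate | CC(C)[C@]1(O)CC[C@@]2(C)C=C[C@](C)(O)C[C@H](OC(=O)c3ccc(O)cc3)[C@@H]12 | target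

**Totals**
Total steps: 24. Longest linear sequence: 23 steps (steps 1–4 and 6–24; step 5 makes the dithiane fragment).

**Steps most likely to fail, with fallbacks**

Step 12 (isopropyl addition to a hindered, enolisable β-acyloxy ketone; a secondary alkyl nucleophile can reduce or enolise instead of adding). The fallback sets out from 15: isopropenylmagnesium bromide with CeCl3 in THF at −78 °C, an sp2 nucleophile without β-hydrogens, adds from the same convex face to give the isopropenyl carbinol F1. Hydrogenation (H2, 5% Pd/C, EtOAc), possible here because no other alkene is present, comes back to the route at 16.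

Step 19 (diastereoselectivity of the key methallylation rests on chelation by the free tertiary hydroxyl; without chelation the Felkin mode gives the C4 epimer). The fallback sets out from 23 and replaces substrate control by reagent control. The tertiary hydroxyl is capped with N-(trimethylsilyl)imidazole to give the silyl ether aldehyde F2. Brown methallylboration with (−)-B-methallyldiisopinocampheylborane (from (+)-α-pinene, adds to the Si face; Et2O, −78 °C, then NaOH/H2O2) gives the silyl ether carbinol F3. K2CO3 in MeOH removes the silyl group and comes back to the route at 25. Whether this reagent is matched to the substrate is not known.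

Step 21 (face selectivity of a homoallylic-hydroxyl-directed epoxidation in a flexible seven-membered ring, followed by the two-stage transposition). The fallback sets out from 26 and uses a Schenck ene reaction instead: singlet oxygen (O2, hν, tetraphenylporphyrin, CH2Cl2, 0 °C) abstracts an allylic hydrogen at C8 and gives the tertiary allylic hydroperoxide F4, with regio- and face isomers to be separated. Reduction with PPh3 comes back to the route at 30, bypassing 27–29.

**Further compounds**
F1 | step 12 | (3S,3aS,4S,6aR)-3-{[tert-butyl(diphenyl)silyl]oxymethyl}-4-hydroxy-6a-methyl-4-(prop-1-en-2-yl)hexahydro-1H-cyclopenta[c]furan-1-one | C[C@@]12CC[C@@](O)(C(C)=C)[C@@H]1[C@@H](CO[Si](c3ccccc3)(c3ccccc3)C(C)(C)C)OC2=O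
F2 | step 19 | (1R,2R,5S)-5-methyl-2-(propan-2-yl)-5-(prop-2-en-1-yl)-2-[(trimethylsilyl)oxy]cyclopentane-1-carbaldehyde | C=CC[C@]1(C)CC[C@@](O[Si](C)(C)C)(C(C)C)[C@@H]1C=O
F3 | step 19 | (1S)-3-methyl-1-[(1S,2R,5S)-5-methyl-2-(propan-2-yl)-5-(prop-2-en-1-yl)-2-(trimethylsilyloxy)cyclopentyl]but-3-en-1-ol | C=CC[C@]1(C)CC[C@@](O[Si](C)(C)C)(C(C)C)[C@@H]1[C@@H](O)CC(C)=C
F4 | step 21 | (3R,3aS,4S,6R,8aS)-6-hydroperoxy-6,8a-dimethyl-3-(propan-2-yl)-1,2,3,3a,4,5,6,8a-octahydroazulene-3,4-diol | CC(C)[C@]1(O)CC[C@@]2(C)C=C[C@](C)(OO)C[C@H](O)[C@@H]12
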